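(The data come from a simulation on assumed constants; the scatter is artificial.)

The slow event in these flasks was the loss of substrate, so I treated it like initiator decay: first-order, with c_substrate falling exponentially from its charge. The question was how far that decay had run by the end.

| flask | substrate | temperature | remark | time |
|---|---|---|---|---|
| south | 0.40 M | 45 °C | run made earlier |  |
| south-east | 0.60 M | 62 °C | run made earlier |  |
| alder | 0.80 M | 50 °C |  | 5.0 h |
| cedar | 0.80 M | 75 °C |  | 5.0 h |

south run (percent of the substrate charged)

| time / h | isomer of the product A / % | isomer of the product B / % | substrate / % | target / % |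
|---|---|---|---|---|
| 0.250 | 0 | 0 | 97 | 4 |
| 0.500 | 1 | 1 | 93 | 5 |
| 1.33 | 4 | 0 | 85 | 9 |
| 3.00 | 10 | 0 | 73 | 23 |

south-east run (percent of the substrate charged)

| time / min | isomer of the product A / % | isomer of the product B / % | substrate / % | target / % |
|---|---|---|---|---|
| 30.0 | 2 | 0 | 67 | 29 |
| 50.0 | 9 | 0 | 57 | 39 |
| 80.0 | 2 | 2 | 47 | 50 |
| 90.0 | 4 | 2 | 46 | 55 |

(readings scatter by 2 percentage points)

- which of these there is most of at the end, counted by the substrate in it, alder (isomer of the product B / isomer of the product A / target / substrate)
- which of these there is most of at the end, counted by the substrate in it, cedar (isomer of the product B / isomer of the product A / target / substrate)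
- the largest of these amounts at the end, in percent of the substrate charged, alder
- the largest of these amounts at the end, in percent of the substrate charged, cedar

- a reading or a percentage of target counts all its forms, free or not

The last south reading gave an apparent constant k of 0.105 /h, and the first south-east reading gave an apparent 0.801 /h, a value that may already contain some slowing. Interpolating ln k on temperature gave 0.191 /h for alder. I then defined the clock number, k times the time, the count of e-foldings the substrate has undergone; for alder it is 0.954, which leaves 38.5% of the substrate.

Could the late slowing of the south-east run reach alder? That run read 46% at 90.0 min, above the 30.1% its own clock gave, and this reading is a c_substrate of 0.276 M. Alder's reckoned end, 0.308 M, stays above that, so I kept the clock for alder and, allowing the isomers the 6.00% of that last reading, expected 55.5% target.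

Cedar's clock reads 19.0, far beyond alder's, so for cedar I looked to the stall instead. Held as the same concentration, it leaves 34.5% substrate and 59.5% target.

The forecast named target in both flasks, at 46% for alder, lower than my figure, and 78% for cedar, higher than mine, with “real risk of a lower plateau”.

The flasks gave target at 60.7% in alder and target at 74.2% in cedar.

    substrate ⇌ target (K = 0.860, k = 0.00450 /min, Ea = 112 kJ/mol, ΔH = −34.0 kJ/mol)
    target ⇌ isomer of the product A (K = 0.340, k = 0.0520 /min, Ea = 97.0 kJ/mol, ΔH = −47.0 kJ/mol)
    isomer of the product A ⇌ isomer of the product B (K = 0.210, k = 0.00150 /min, Ea = 109 kJ/mol, ΔH = 35.0 kJ/mol)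
    isomer of the product B ⇌ substrate (k = 5.40 × 10⁻⁴ /min, Ea = 118 kJ/mol)
    crystals ⇌ target, rate k5*(cs5 - [target]) while solid is left; crystals form when [target] > cs5 (solubility = 0.0650 M, k = 0.0590 /min)
    (constants at 50 °C)

In alder, substrate turned into target while crystals grew to 50.6%, and the clock kept pace, giving 62.1% substrate at 2.50 h against 56.9% in the flask, and 38.5% at the end against 35.0%. In cedar, whose clock allows hardly any substrate, half of the crystal turnover was done by 0.925 h, and substrate stood at 24.5% at 5.00 h, below my 34.5%, and at 23.4% at 50.0 h.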